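**Plan**

- Retrosynthesis: the oxolane (O1, C2 with the hydroxyphenyl ring, C3 with C9, C4 with C7', C5) is opened at O1–C2. The two acetates and two silyl ethers are then removed, the C9 and C7' oxygens are tied back into a γ-lactone, and C3–C2 (benzylation) and C4–C7' (aldol) are cut.
- Enabling feature: C2 bears the only ring with a free para-OH, so its C–H can be oxidised to a p-quinone methide whose methide carbon lies four bonds from the oxygen on C5. The anisyl ring on C7' has no such option.
- Forward: an imide aldol with 4-methoxybenzaldehyde joins C4–C7' and closes a temporary lactone ring. The carboxyl becomes the silylated C5 carbinol, enolate benzylation joins C3–C2, reduction opens the lactone, acetylation and desilylation follow, and the oxolane ring closes last.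
- Stereochemistry: C7' and C4 come from the (S)-4-benzyloxazolidinone syn-aldol, C3 from alkylation trans to the C4 substituent, and C2 from the reversible, substrate-controlled closure to the all-trans ring.

Key step: step 13

Remark: the open aldol adduct is assumed to lactonise on warming and work-up, as methyl succinate aldolates normally do; lignan-style locants (C2–C5, C7', C9) are used throughout and TBS stands for tert-butyldimethylsilyl.

**Route**

Step 1
Reactants: 1 (S)-4-benzyl-1,3-oxazolidin-2-one; 2 methyl 4-chloro-4-oxobutanoate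
Product: 4 methyl 4-[(4S)-4-benzyl-2-oxo-1,3-oxazolidin-3-yl]-4-oxobutanoate, via N-lithio oxazolidinone 3 (not isolated)
Conditions: n-BuLi, THF, −78 °C; then 2, −78 to 0 °C
Reagents that add atoms: none
Why: This is a standard N-acylation of a lithiated oxazolidinone, in which the acid chloride end of 2 reacts far faster than its methyl ester, so the succinate half-ester imide should form cleanly with no new stereocentre.

Step 2
Reactants: 4 methyl 4-[(4S)-4-benzyl-2-oxo-1,3-oxazolidin-3-yl]-4-oxobutanoate; 5 4-methoxybenzaldehyde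
Product: 8 (4S)-4-benzyl-3-{[(2S,3S)-2-(4-methoxyphenyl)-5-oxooxolan-3-yl]carbonyl}-1,3-oxazolidin-2-one (trans lactone), via Z-boron enolate 6 (not isolated), via open syn-aldol ester 7 (not isolated)
Conditions: Bu2BOTf, i-Pr2NEt, CH2Cl2, −78 to 0 °C; 5, −78 °C to rt; aq. NaH2PO4/Na2HPO4 (pH 7), MeOH, 30% H2O2, 0 °C
Reagents that add atoms: none
Why: In this Evans syn-aldol reaction the Z-boron enolate 6 adds to the aldehyde through a closed chair (Zimmerman–Traxler) transition state on the face remote from the benzyl group of the (S)-auxiliary, which sets C4 and C7' as the syn (S,S) pair, and the aldol oxygen of 7 then displaces methoxide from the ester to close the trans γ-lactone.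

Step 3
Reactants: 8 (4S)-4-benzyl-3-{[(2S,3S)-2-(4-methoxyphenyl)-5-oxooxolan-3-yl]carbonyl}-1,3-oxazolidin-2-one
Product: 10 (2S,3S)-2-(4-methoxyphenyl)-5-oxooxolane-3-carboxylic acid, via peroxy acid 9 (not isolated)
Conditions: LiOH, 30% H2O2, THF/H2O, 0 °C; aq. Na2SO3; 1 M HCl to pH 2
Reagents that add atoms: hydrogen peroxide, OO
Why: Lithium hydroperoxide hydrolysis of an N-acyl oxazolidinone attacks the exocyclic carbonyl selectively, sulfite reduces peracid 9, and acidification re-closes any opened γ-lactone, so the auxiliary should be released without disturbing C4 or C7'.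

Step 4
Reactants: 10 (2S,3S)-2-(4-methoxyphenyl)-5-oxooxolane-3-carboxylic acid
Product: 11 (4R,5S)-4-(hydroxymethyl)-5-(4-methoxyphenyl)oxolan-2-one
Conditions: BH3·SMe2, THF, 0 °C to rt; MeOH
Reagents that add atoms: none
Why: Borane reduces a free carboxylic acid much faster than a lactone (chemoselective borane reduction through the acyloxyborane), so C5 should reach the alcohol level with the ring and both stereocentres intact.

Step 5
Reactants: 11 (4R,5S)-4-(hydroxymethyl)-5-(4-methoxyphenyl)oxolan-2-one
Product: 12 (4R,5S)-4-[(tert-butyldimethylsilyloxy)methyl]-5-(4-methoxyphenyl)oxolan-2-one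
Conditions: t-BuMe2SiCl, imidazole, DMF, 0 °C to rt
Reagents that add atoms: tert-butyldimethylsilyl chloride, CC(C)(C)[Si](C)(C)Cl
Why: Imidazole-promoted silylation of the primary alcohol is fast and mild, which caps the C5 oxygen before it can translactonise and keeps it distinct from the C9 oxygen released later.

Step 6
Reactants: 13 4-hydroxybenzaldehyde
Product: 14 4-(tert-butyldimethylsilyloxy)benzaldehyde
Conditions: t-BuMe2SiCl, imidazole, DMF, rt
Reagents that add atoms: tert-butyldimethylsilyl chloride, CC(C)(C)[Si](C)(C)Cl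
Why: Imidazole-promoted silylation of the phenol gives an aryl silyl ether that tolerates hydride, phosphine and amide base and is cleaved by fluoride at the end.

Step 7
Reactants: 14 4-(tert-butyldimethylsilyloxy)benzaldehyde
Product: 15 [4-(tert-butyldimethylsilyloxy)phenyl]methanol
Conditions: NaBH4, MeOH, 0 °C
Reagents that add atoms: none
Why: Borohydride reduction of an aryl aldehyde to the benzylic alcohol is chemoselective and leaves the aryl silyl ether untouched.

Step 8
Reactants: 15 [4-(tert-butyldimethylsilyloxy)phenyl]methanol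
Product: 16 4-(tert-butyldimethylsilyloxy)benzyl bromide
Conditions: CBr4, PPh3, CH2Cl2, 0 °C; used at once
Reagents that add atoms: carbon tetrabromide, BrC(Br)(Br)Br
Why: The Appel reaction converts the benzylic alcohol to the bromide under neutral conditions, so the aryl silyl ether should survive.

Step 9
Reactants: 12 (4R,5S)-4-[(tert-butyldimethylsilyloxy)methyl]-5-(4-methoxyphenyl)oxolan-2-one; 16 4-(tert-butyldimethylsilyloxy)benzyl bromide
Product: 18 (3S,4R,5S)-3-[4-(tert-butyldimethylsilyloxy)benzyl]-4-[(tert-butyldimethylsilyloxy)methyl]-5-(4-methoxyphenyl)oxolan-2-one, via lithium lactone enolate 17 (not isolated)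
Conditions: LiN(SiMe3)2, THF, −78 °C; then 16, −78 to −40 °C
Reagents that add atoms: none
Why: Alkylation of the lithium lactone enolate 17 with a reactive benzylic bromide follows the usual course for β-substituted γ-butyrolactones, the electrophile entering anti to the silyloxymethyl group on C4, which sets C3 trans to C4 (3S).

Step 10
Reactants: 18 (3S,4R,5S)-3-[4-(tert-butyldimethylsilyloxy)benzyl]-4-[(tert-butyldimethylsilyloxy)methyl]-5-(4-methoxyphenyl)oxolan-2-one
Product: 19 (1S,2R,3S)-3-[4-(tert-butyldimethylsilyloxy)benzyl]-2-[(tert-butyldimethylsilyloxy)methyl]-1-(4-methoxyphenyl)butane-1,4-diol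
Conditions: LiBH4, THF, 0 °C to rt; sat. aq. NH4Cl
Reagents that add atoms: none
Why: LiBH4 reduces the lactone to the 1,4-diol (hydride reduction of an ester) without affecting the silyl ethers or any stereocentre, and the near-neutral work-up avoids acid-induced cyclisation of the anisylic alcohol.

Step 11
Reactants: 19 (1S,2R,3S)-3-[4-(tert-butyldimethylsilyloxy)benzyl]-2-[(tert-butyldimethylsilyloxy)methyl]-1-(4-methoxyphenyl)butane-1,4-diol
Product: 20 (1S,2R,3S)-3-[4-(tert-butyldimethylsilyloxy)benzyl]-2-[(tert-butyldimethylsilyloxy)methyl]-1-(4-methoxyphenyl)butane-1,4-diyl diacetate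
Conditions: Ac2O, pyridine, 4-(dimethylamino)pyridine (cat.), CH2Cl2, 0 °C to rt
Reagents that add atoms: acetic anhydride, CC(=O)OC(C)=O
Why: Nucleophile-catalysed acylation with acetic anhydride esterifies the primary C9 and the secondary benzylic C7' hydroxyls alike, fixing both acetates of the target before the C5 oxygen is uncovered.

Step 12
Reactants: 20 (1S,2R,3S)-3-[4-(tert-butyldimethylsilyloxy)benzyl]-2-[(tert-butyldimethylsilyloxy)methyl]-1-(4-methoxyphenyl)butane-1,4-diyl diacetate
Product: 21 (1S,2R,3S)-2-(hydroxymethyl)-3-(4-hydroxybenzyl)-1-(4-methoxyphenyl)butane-1,4-diyl diacetate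
Conditions: HF·pyridine, pyridine, THF, 0 °C to rt
Reagents that add atoms: none
Why: Fluoride-mediated desilylation, driven by the strong Si–F bond, removes the alkyl and the aryl silyl ether, and the pyridine-buffered, weakly acidic medium generates no alkoxide, so the acetates should neither migrate nor hydrolyse.

Step 13
Reactants: 21 (1S,2R,3S)-2-(hydroxymethyl)-3-(4-hydroxybenzyl)-1-(4-methoxyphenyl)butane-1,4-diyl diacetate
Product: 23 (S)-[(3R,4S,5R)-4-(acetoxymethyl)-5-(4-hydroxyphenyl)oxolan-3-yl](4-methoxyphenyl)methyl acetate (the target; 2R,3S,4R,7'S in the locants used here), via p-quinone methide 22 (not isolated)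
Conditions: DDQ (2,3-dichloro-5,6-dicyano-1,4-benzoquinone, 1.05 equiv), 4 Å molecular sieves, CH2Cl2, 0 °C to rt
Reagents that add atoms: none
Why: DDQ removes a hydride equivalent from the C2 methylene para to the free phenolic OH and the phenol proton is lost, giving p-quinone methide 22; the closest known reaction type is the quinone dehydrogenation of 4-alkylphenols with capture of the quinone methide by an alcohol, here made intramolecular. Ring closure is 5-exo-trig: the oxygen on C5 attacks the exocyclic methide carbon, O1–C2 forms and the dienone re-aromatises to the phenol. C2 is set under substrate control by C3 and C4, since the envelope-like transition state that keeps the acetoxymethyl and the acetoxy(aryl)methyl groups pseudo-equatorial places the aryl group anti to the C3 substituent, and because 2-(4-hydroxyphenyl)oxolanes re-ionise in the weakly acidic medium left by the reduced quinone the closure can equilibrate toward the all-trans (2R) isomer. The step needs site selectivity between the two benzylic positions and chemoselectivity among nucleophiles: only the ring on C2 has a free OH and can become a neutral quinone methide, the C7' hydrogen is deactivated by its acetoxy group, the acetates are poor nucleophiles and the anisyl carbons able to reach C2 are meta to the methoxy group. One equivalent of oxidant under anhydrous conditions should limit a second oxidation at the C2–H of the product.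

**Compound list**

1 | (S)-4-benzyl-1,3-oxazolidin-2-one | O=C1N[C@@H](Cc2ccccc2)CO1 | starting material
2 | methyl 4-chloro-4-oxobutanoate | COC(=O)CCC(Cl)=O | starting material
3 | lithium (4S)-4-benzyl-2-oxo-1,3-oxazolidin-3-ide (N-lithio oxazolidinone) | [Li]N1[C@@H](Cc2ccccc2)COC1=O | intermediate
4 | methyl 4-[(4S)-4-benzyl-2-oxo-1,3-oxazolidin-3-yl]-4-oxobutanoate | COC(=O)CCC(=O)N1[C@@H](Cc2ccccc2)COC1=O | intermediate
5 | 4-methoxybenzaldehyde | COc1ccc(C=O)cc1 | starting material
6 | dibutylboron Z-enolate of 4, methyl (Z)-4-[(4S)-4-benzyl-2-oxo-1,3-oxazolidin-3-yl]-4-(dibutylboranyloxy)but-3-enoate | COC(=O)C/C=C(\OB(CCCC)CCCC)N1[C@@H](Cc2ccccc2)COC1=O | intermediate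
7 | methyl (3S,4S)-3-{[(4S)-4-benzyl-2-oxo-1,3-oxazolidin-3-yl]carbonyl}-4-hydroxy-4-(4-methoxyphenyl)butanoate (open syn-aldol ester) | COc1ccc([C@@H](O)[C@H](CC(=O)OC)C(=O)N2[C@@H](Cc3ccccc3)COC2=O)cc1 | intermediate
8 | (4S)-4-benzyl-3-{[(2S,3S)-2-(4-methoxyphenyl)-5-oxooxolan-3-yl]carbonyl}-1,3-oxazolidin-2-one (trans lactone) | COc1ccc([C@H]2OC(=O)C[C@@H]2C(=O)N2[C@@H](Cc3ccccc3)COC2=O)cc1 | intermediate
9 | (2S,3S)-2-(4-methoxyphenyl)-5-oxooxolane-3-carboperoxoic acid | COc1ccc([C@H]2OC(=O)C[C@@H]2C(=O)OO)cc1 | intermediate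
10 | (2S,3S)-2-(4-methoxyphenyl)-5-oxooxolane-3-carboxylic acid | COc1ccc([C@H]2OC(=O)C[C@@H]2C(=O)O)cc1 | intermediate
11 | (4R,5S)-4-(hydroxymethyl)-5-(4-methoxyphenyl)oxolan-2-one | COc1ccc([C@H]2OC(=O)C[C@@H]2CO)cc1 | intermediate
12 | (4R,5S)-4-[(tert-butyldimethylsilyloxy)methyl]-5-(4-methoxyphenyl)oxolan-2-one | COc1ccc([C@H]2OC(=O)C[C@@H]2CO[Si](C)(C)C(C)(C)C)cc1 | intermediate
13 | 4-hydroxybenzaldehyde | O=Cc1ccc(O)cc1 | starting material
14 | 4-(tert-butyldimethylsilyloxy)benzaldehyde | O=Cc1ccc(O[Si](C)(C)C(C)(C)C)cc1 | intermediate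
15 | [4-(tert-butyldimethylsilyloxy)phenyl]methanol | OCc1ccc(O[Si](C)(C)C(C)(C)C)cc1 | intermediate
16 | 4-(tert-butyldimethylsilyloxy)benzyl bromide | BrCc1ccc(O[Si](C)(C)C(C)(C)C)cc1 | intermediate
17 | lithium enolate of lactone 12 (O-lithio, C4 and C5 as in 12) | COc1ccc([C@H]2OC(O[Li])=C[C@@H]2CO[Si](C)(C)C(C)(C)C)cc1 | intermediate
18 | (3S,4R,5S)-3-[4-(tert-butyldimethylsilyloxy)benzyl]-4-[(tert-butyldimethylsilyloxy)methyl]-5-(4-methoxyphenyl)oxolan-2-one | COc1ccc([C@H]2OC(=O)[C@@H](Cc3ccc(O[Si](C)(C)C(C)(C)C)cc3)[C@@H]2CO[Si](C)(C)C(C)(C)C)cc1 | intermediate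
19 | (1S,2R,3S)-3-[4-(tert-butyldimethylsilyloxy)benzyl]-2-[(tert-butyldimethylsilyloxy)methyl]-1-(4-methoxyphenyl)butane-1,4-diol | COc1ccc([C@@H](O)[C@@H](CO[Si](C)(C)C(C)(C)C)[C@H](Cc2ccc(O[Si](C)(C)C(C)(C)C)cc2)CO)cc1 | intermediate
20 | (1S,2R,3S)-3-[4-(tert-butyldimethylsilyloxy)benzyl]-2-[(tert-butyldimethylsilyloxy)methyl]-1-(4-methoxyphenyl)butane-1,4-diyl diacetate | COc1ccc([C@@H](OC(C)=O)[C@@H](CO[Si](C)(C)C(C)(C)C)[C@H](Cc2ccc(O[Si](C)(C)C(C)(C)C)cc2)COC(C)=O)cc1 | intermediate
21 | (1S,2R,3S)-2-(hydroxymethyl)-3-(4-hydroxybenzyl)-1-(4-methoxyphenyl)butane-1,4-diyl diacetate | COc1ccc([C@@H](OC(C)=O)[C@@H](CO)[C@H](Cc2ccc(O)cc2)COC(C)=O)cc1 | intermediate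
22 | p-quinone methide of 21: the C2 carbon is the exocyclic =CH of a 4-alkylidenecyclohexa-2,5-dien-1-one, the other centres as in 21 | COc1ccc([C@@H](OC(C)=O)[C@@H](CO)[C@H](C=C2C=CC(=O)C=C2)COC(C)=O)cc1 | intermediate
23 | (S)-[(3R,4S,5R)-4-(acetoxymethyl)-5-(4-hydroxyphenyl)oxolan-3-yl](4-methoxyphenyl)methyl acetate, all-trans oxolane | COc1ccc([C@@H](OC(C)=O)[C@H]2CO[C@@H](c3ccc(O)cc3)[C@@H]2COC(C)=O)cc1 | target

**Step count and weak points**

Total step count: 13. Longest linear sequence: 10 steps (steps 1–5 and 9–13); steps 6–8 are a three-step side branch to bromide 16.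

Steps most likely to fail:

Step 13. The oxidation may not stop at the quinone methide stage. Possible failure processes are a second hydride loss at the benzylic ether C–H of the product, phenoxyl radical coupling in place of hydride loss, and tautomerisation of the quinone methide to the styrene before the hydroxyl adds. The fallback makes the same quinone methide by 1,6-elimination from a C2-oxygenated precursor instead of by C–H oxidation. It sets out from lithium enolate 17 (made from lactone 12 as in step 9) and aldehyde 14. Aldol addition at −78 °C, again anti to the C4 substituent, should give aldol lactone F1 as a mixture of carbinol epimers, both of which are usable because that carbon becomes planar later. LiBH4 in THF should reduce it to triol F2, and Ac2O with pyridine and catalytic 4-(dimethylamino)pyridine should give triacetate F3. HF·pyridine should remove both silyl groups to give phenol alcohol triacetate F4. On exposure to aq. NaHCO3 in MeCN the 4-hydroxybenzylic acetate of F4 should lose acetic acid by 1,6-elimination. This route returns to the main route at quinone methide 22, which closes to target 23 as in step 13.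

Step 12. Cleavage of the aryl silyl ether may be slow, and on long exposure the C7' acetyl group may shift to the freed C5 hydroxyl or the anisylic acetate may ionise. The fallback changes the order of events so that the C5 hydroxyl is released only in the flask in which it is consumed. It sets out from bis-silyl diacetate 20. KHF2 in MeOH, which is selective for aryl silyl ethers, should give phenol F5 with the C5 silyl ether intact. DDQ in CH2Cl2/MeOH at 0 °C should oxidise F5 to silylated quinone methide F6, which methanol captures to give benzylic methyl ether F7 as C2 epimers. Aqueous HF in MeCN should then cleave the primary silyl ether to hydroxy methyl ether F8. In the same acidic medium F8 should lose methanol to give quinone methide 22 in O-protonated form, which the new hydroxyl closes to target 23 under the same thermodynamic control. The route is rejoined at 22 and 23.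

Step 9. The bromide may approach the wrong enolate face, a second alkylation may occur, or the labile silyloxybenzyl bromide may decompose before it is consumed. The fallback alkylates at the carboxylic acid stage, where the carboxylate on C4 is a larger, charged directing group. It sets out from acid 10. Double deprotonation with LiN(SiMe3)2 (2.2 equiv) in THF at −78 °C should give dilithium enolate carboxylate F9, and bromide 16 should alkylate it trans to the carboxylate to give benzylated acid F10. BH3·SMe2 should reduce the acid to hydroxymethyl lactone F11, and t-BuMe2SiCl with imidazole returns to the route at lactone 18.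

**Further compounds**

F1 | step 13 | 3,4-trans-4,5-trans aldol lactone, (4R,5S)-3-{hydroxy[4-(tert-butyldimethylsilyloxy)phenyl]methyl}-4-[(tert-butyldimethylsilyloxy)methyl]-5-(4-methoxyphenyl)oxolan-2-one, carbinol epimers | COc1ccc([C@H]2OC(=O)[C@@H](C(O)c3ccc(O[Si](C)(C)C(C)(C)C)cc3)[C@@H]2CO[Si](C)(C)C(C)(C)C)cc1
F2 | step 13 | triol from reduction of F1, free hydroxyls at C7', C9 and C2, silyl ethers at the C5 oxygen and the phenol | COc1ccc([C@@H](O)[C@@H](CO[Si](C)(C)C(C)(C)C)[C@H](C(O)c2ccc(O[Si](C)(C)C(C)(C)C)cc2)CO)cc1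
F3 | step 13 | triacetate of F2 (acetates at C7', C9 and C2) | COc1ccc([C@@H](OC(C)=O)[C@@H](CO[Si](C)(C)C(C)(C)C)[C@H](C(OC(C)=O)c2ccc(O[Si](C)(C)C(C)(C)C)cc2)COC(C)=O)cc1
F4 | step 13 | phenol alcohol triacetate (free phenol and free C5 hydroxyl, acetates at C7', C9 and C2) | COc1ccc([C@@H](OC(C)=O)[C@@H](CO)[C@H](C(OC(C)=O)c2ccc(O)cc2)COC(C)=O)cc1
F5 | step 12 | phenol with the C5 silyl ether retained, (1S,2R,3S)-2-[(tert-butyldimethylsilyloxy)methyl]-3-(4-hydroxybenzyl)-1-(4-methoxyphenyl)butane-1,4-diyl diacetate | COc1ccc([C@@H](OC(C)=O)[C@@H](CO[Si](C)(C)C(C)(C)C)[C@H](Cc2ccc(O)cc2)COC(C)=O)cc1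
F6 | step 12 | silylated p-quinone methide of F5 | COc1ccc([C@@H](OC(C)=O)[C@@H](CO[Si](C)(C)C(C)(C)C)[C@H](C=C2C=CC(=O)C=C2)COC(C)=O)cc1
F7 | step 12 | benzylic methyl ether at C2 (C2 epimers), C5 silyl ether retained | COc1ccc([C@@H](OC(C)=O)[C@@H](CO[Si](C)(C)C(C)(C)C)[C@H](C(OC)c2ccc(O)cc2)COC(C)=O)cc1
F8 | step 12 | hydroxy methyl ether (free C5 hydroxyl, methoxy at C2) | COc1ccc([C@@H](OC(C)=O)[C@@H](CO)[C@H](C(OC)c2ccc(O)cc2)COC(C)=O)cc1
F9 | step 9 | dilithium enolate carboxylate of acid 10 | COc1ccc([C@H]2OC(O[Li])=C[C@@H]2C(=O)O[Li])cc1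
F10 | step 9 | (2S,3S,4S)-4-[4-(tert-butyldimethylsilyloxy)benzyl]-2-(4-methoxyphenyl)-5-oxooxolane-3-carboxylic acid | COc1ccc([C@H]2OC(=O)[C@@H](Cc3ccc(O[Si](C)(C)C(C)(C)C)cc3)[C@@H]2C(=O)O)cc1
F11 | step 9 | (3S,4R,5S)-3-[4-(tert-butyldimethylsilyloxy)benzyl]-4-(hydroxymethyl)-5-(4-methoxyphenyl)oxolan-2-one | COc1ccc([C@H]2OC(=O)[C@@H](Cc3ccc(O[Si](C)(C)C(C)(C)C)cc3)[C@@H]2CO)cc1
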